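Count what one turn of the main reaction costs in nucleophile before counting anything else; the meeting on this flask began there.

electrophile 1.0 mM; nucleophile 0.900 mM; free base 2.00 mM; time 3.0 min

- part of the electrophile that has reacted at 3.0 min
- share of the unused nucleophile that is free and not bound as protonated nucleophile, at 3.0 min

    acid set free + free base ⇌ salt of the base (K1 = 2.2 × 10⁶ M⁻¹, k1 = 190 M⁻¹ s⁻¹)
    electrophile + target → side product (k2 = 7.6 M⁻¹ s⁻¹)
    nucleophile + acid set free ⇌ protonated nucleophile, settled at all times (K3 = 3.4 × 10⁶ M⁻¹)
    2 free base → self-condensation product (k4 = 2.7 M⁻¹ s⁻¹)
    electrophile + nucleophile → acid set free + target (k5 = 8.1 M⁻¹ s⁻¹)

- a species is counted by the electrophile in it: one side product counts as two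
- where a step has two of a species, its rate is k times that concentration squared, and two are used at each turn
- run time (flask): 3.0 min

The bench chemist argued that free base should take the acid set free, since its balance figure at the charge, 4400, is larger than the nucleophile's 3100. The kineticist answered that balance is not a clock. Free acid meets base with a forward half-life of 1.8 s, but so little acid is unbound that bound acid leaves with a half-life near 93.0 min at the charge, far longer than the 3.0 min run.

The meeting therefore agreed that in this flask each turn costs two nucleophile, one reacted and one protonated. It named the turn allowance, the nucleophile charged divided by two, 0.450 mM. Even at two electrophile per turn, counting the side product, that asks less than the electrophile charged, which makes the nucleophile the limiting reagent in this flask.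

My own reckoning, as minute-taker, followed. Free nucleophile falls pseudo-first-order, at twice the step 5 constant times the electrophile, so I replaced the electrophile's curve by a mean. A turn uses one electrophile, or two once step 2 takes its target, and from the midpoint of those ends I set the mean at 0.662 mM. The exponent is 1.93, leaving 14.5% of the nucleophile free after 0.385 mM of turns. Both steps carry electrophile, so target follows from nucleophile spent without a clock: with step 2's constant over twice step 5's, 0.469, it comes to 0.220 mM. That gives 55.0% reacted and a free share of 25.3%. As a check, the reckoned end of 0.450 mM puts the straight chord at 0.725 mM, which gives 57.9%. The electrophile goes faster at the start than at the reckoned end, so its curve lies below that chord and I keep my figure, with 2.9 percentage points of doubt.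

The forecast gave 54.5% and a free share of 28%, above mine, holding that “acid set free stays almost entirely on the nucleophile”.

The simulation gives 54.6% and 27.5%, with 15.8% of this flask's nucleophile free against my 14.5%. This flask's target and side product make 0.384 mM of turns, under the allowance. The neighbouring flask holds 4.0 mM of electrophile and has the same allowance. The same reckoning there, with a mean electrophile of 3.66 mM and an exponent of 10.7, gives 22.4% reacted. That flask shows more, 24.6%. Its target and side product make 0.506 mM of turns, over the allowance, and it holds 0.122 mM of salt of the base.

All constants stand for no real mixture; the flask was simulated.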